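**Assumption:** Eryvarin F has no stereocentres and no stereogenic alkenes (both prenyl termini are gem-dimethyl), so it is achiral; no stereocontrol step is needed. Catalysts, bases, solvents and water are not numbered. This route is designed on paper and has not been run.

## Retrosynthetic overview

1. Eryvarin F ⇒ global MOM removal from its tris-MOM ether.
2. C6/C8 prenyl groups ⇒ one double Suzuki–Miyaura prenylation of a 6,8-dibromide with prenyl-Bpin (no Claisen chemistry).
3. Key disconnection: C3–O–aryl bond ⇒ Chan–Lam O-arylation of a 3-hydroxychromone with a 2,4-bis(MOM-oxy)phenylboronic acid. This replaces the usual ω-aryloxyacetophenone + C1 cyclisation.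
4. 3-Hydroxychromone ⇒ nitrosative oxidation/aromatisation of dibrominated 7-hydroxychroman-4-one (commercial).
5. Ring order: the benzopyranone bicycle is purchased and only oxidised (chromanone → chromone, step 2); the intact B-ring is attached in step 6.

## Route

**Step 1**
Reactants: 1, 7-hydroxychroman-4-one; 2, N-bromosuccinimide (2.05 equiv)
Product: 3, 6,8-dibromo-7-hydroxychroman-4-one
Conditions: NBS, MeCN, 0 °C → rt
Reagents that add atoms: N-bromosuccinimide (2), O=C1CCC(=O)N1Br
Why: Electrophilic aromatic bromination; C6 and C8 are each activated by both the 7-OH and O1 while C5 is meta to both, so dibromination is regiospecific and far faster than ketone α-bromination.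

**Step 2**
Reactants: 3, 6,8-dibromo-7-hydroxychroman-4-one
Product: 4, 6,8-dibromo-3,7-dihydroxy-4H-chromen-4-one
Conditions: isoamyl nitrite (3 equiv), conc. HCl, EtOH, 0 °C → 70 °C
Reagents that add atoms: water, O (supplies the C3 oxygen by hydrolysis of the 3-oximino intermediate); isoamyl nitrite, CC(C)CCON=O, is the nitrosating agent and its N–O unit is lost.
Why: Classical Kostanecki-type α-nitrosation of a chromanone: the acid enol is nitrosated at C3, the 3-oxime hydrolyses to the 3,4-dione, and this enolises to the aromatic 3-hydroxy-4-pyranone; the bromines block C-nitrosation of the phenol ring.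

**Step 3**
Reactants: 4, 6,8-dibromo-3,7-dihydroxy-4H-chromen-4-one; 5, chloromethyl methyl ether (MOMCl, 1.05 equiv)
Product: 6, 6,8-dibromo-3-hydroxy-7-(methoxymethoxy)-4H-chromen-4-one
Conditions: MOMCl, i-Pr2NEt (1.1 equiv), CH2Cl2/DMF, 0 °C
Reagents that add atoms: chloromethyl methyl ether (5), COCCl
Why: Selective O-alkylation; the 7-OH is a vinylogous acid flanked by two bromines (estimated pKa about 5–6) and is the only OH ionised by one equivalent of base, while the 3-OH (pKa about 9) is H-bonded to C4=O, matching the known 7-over-3 alkylation order of flavonols.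

**Step 4**
Reactants: 7, 4-bromoresorcinol (4-bromobenzene-1,3-diol); 5, chloromethyl methyl ether (2.5 equiv)
Product: 8, 1-bromo-2,4-bis(methoxymethoxy)benzene
Conditions: MOMCl, i-Pr2NEt, CH2Cl2, 0 °C → rt
Reagents that add atoms: chloromethyl methyl ether (5), COCCl
Why: Standard bis-MOM protection of a phenol (Williamson-type O-alkylation).

**Step 5**
Reactants: 8, 1-bromo-2,4-bis(methoxymethoxy)benzene; 9, triisopropyl borate
Product: 10, [2,4-bis(methoxymethoxy)phenyl]boronic acid
Conditions: n-BuLi, THF, −78 °C; B(Oi-Pr)3, −78 °C → rt; sat. aq. NH4Cl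
Reagents that add atoms: triisopropyl borate (9), CC(C)OB(OC(C)C)OC(C)C (boron); water, O (the two B–OH oxygens)
Why: Br–Li exchange gives an aryllithium stabilised by the ortho-OMOM group, borate trapping and buffered hydrolysis give the boronic acid without cleaving the acetals.

**Step 6 (key step)**
Reactants: 6, 6,8-dibromo-3-hydroxy-7-(methoxymethoxy)-4H-chromen-4-one; 10, [2,4-bis(methoxymethoxy)phenyl]boronic acid (2.5 equiv, added in portions)
Product: 11, 3-[2,4-bis(methoxymethoxy)phenoxy]-6,8-dibromo-7-(methoxymethoxy)-4H-chromen-4-one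
Conditions: Cu(OAc)2 (1.5 equiv), pyridine (5 equiv), 4 Å MS, CH2Cl2, dry air, rt, 24–48 h
Reagents that add atoms: none (all product atoms come from 6 and 10)
Why: Proposed new method: Chan–Lam–Evans oxidative O-arylation extended to a 3-hydroxychromone; the acidic, phenol-like enolic 3-OH binds Cu(II), aryl transfer from boron gives a Cu(aryl)(enolate) that is oxidised to Cu(III) and reductively eliminates the C3–O–aryl bond at rt, leaving the C–Br bonds and MOM acetals untouched; the closest known reaction type is Cu(OAc)2/pyridine diaryl-ether synthesis from phenols and arylboronic acids.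

**Step 7**
Reactants: 11, the dibromo aryl ether from step 6; 12, prenylboronic acid pinacol ester (4,4,5,5-tetramethyl-2-(3-methylbut-2-en-1-yl)-1,3,2-dioxaborolane, 4 equiv)
Product: 13, 3-[2,4-bis(methoxymethoxy)phenoxy]-7-(methoxymethoxy)-6,8-bis(3-methylbut-2-en-1-yl)-4H-chromen-4-one
Conditions: Pd(dppf)Cl2·CH2Cl2 (10 mol %), CsF (6 equiv), degassed THF, 70 °C
Reagents that add atoms: prenylboronic acid pinacol ester (12), CC(C)=CCB1OC(C)(C)C(C)(C)O1
Why: Double Suzuki–Miyaura allyl–aryl coupling; the bidentate dppf ligand lets the allyl-Pd intermediate equilibrate (σ–π–σ) to the less hindered primary terminus, giving the linear prenyl group, and the chromone and acetals tolerate the mild fluoride base.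

**Step 8**
Reactants: 13, the tris-MOM diprenyl chromone from step 7
Product: 14, Eryvarin F, 3-(2,4-dihydroxyphenoxy)-7-hydroxy-6,8-bis(3-methylbut-2-en-1-yl)-4H-chromen-4-one
Conditions: 3 M aq. HCl/MeOH (1:5), 40–45 °C, monitored; NaHCO3 quench
Reagents that add atoms: none
Why: Acid-catalysed acetal hydrolysis of the three aryl MOM ethers; dilute HCl in MeOH at mild temperature is the standard way to unmask MOM-protected prenylated phenols without cyclising the ortho-prenyl phenol to a chroman.

## Compound list

1 | 7-hydroxychroman-4-one | O=C1CCOc2cc(O)ccc12 | starting material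
2 | N-bromosuccinimide | O=C1CCC(=O)N1Br | starting material (reagent)
3 | 6,8-dibromo-7-hydroxychroman-4-one | O=C1CCOc2c(Br)c(O)c(Br)cc12 | intermediate
4 | 6,8-dibromo-3,7-dihydroxy-4H-chromen-4-one | O=c1c(O)coc2c(Br)c(O)c(Br)cc12 | intermediate
5 | chloromethyl methyl ether (MOMCl) | COCCl | starting material (reagent)
6 | 6,8-dibromo-3-hydroxy-7-(methoxymethoxy)-4H-chromen-4-one | O=c1c(O)coc2c(Br)c(OCOC)c(Br)cc12 | intermediate
7 | 4-bromoresorcinol | Oc1ccc(Br)c(O)c1 | starting material
8 | 1-bromo-2,4-bis(methoxymethoxy)benzene | COCOc1ccc(Br)c(OCOC)c1 | intermediate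
9 | triisopropyl borate | CC(C)OB(OC(C)C)OC(C)C | starting material (reagent)
10 | [2,4-bis(methoxymethoxy)phenyl]boronic acid | COCOc1ccc(B(O)O)c(OCOC)c1 | intermediate
11 | 3-[2,4-bis(methoxymethoxy)phenoxy]-6,8-dibromo-7-(methoxymethoxy)-4H-chromen-4-one | O=c1c(Oc3ccc(OCOC)cc3OCOC)coc2c(Br)c(OCOC)c(Br)cc12 | intermediate
12 | prenylboronic acid pinacol ester | CC(C)=CCB1OC(C)(C)C(C)(C)O1 | starting material
13 | 3-[2,4-bis(methoxymethoxy)phenoxy]-7-(methoxymethoxy)-6,8-bis(3-methylbut-2-en-1-yl)-4H-chromen-4-one | CC(C)=CCc1cc2c(=O)c(Oc3ccc(OCOC)cc3OCOC)coc2c(CC=C(C)C)c1OCOC | intermediate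
14 | Eryvarin F (achiral) | CC(C)=CCc1cc2c(=O)c(Oc3ccc(O)cc3O)coc2c(CC=C(C)C)c1O | target

## Summary

**Total step count:** 8.

**Longest linear sequence:** 6 steps (1 → 3 → 4 → 6 → 11 → 13 → 14); the boronic acid branch (7 → 8 → 10) is 2 steps.

**Three steps most likely to fail, with fallbacks:**

1. **Step 6 (Chan–Lam on the chelating 3-hydroxychromone with an ortho-alkoxy boronic acid).** Risks are a stable Cu chelate that does not turn over, or protodeboronation. Fallback: switch to SNAr plus oxygen installation. React the anion of 6 with 4-fluoro-3-(methoxymethoxy)benzaldehyde (K2CO3, DMF), then Dakin/Baeyer–Villiger oxidation (mCPBA, then K2CO3/MeOH) of the para-CHO to the 4'-OH and MOM-protect, rejoining at 11. This is done at the dibromide stage, so no alkenes are exposed to peracid.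

2. **Step 7 (double prenyl Suzuki).** Risks are branched (reverse-prenyl) isomer, mono-coupling, or protodebromination at the hindered C8. Fallback: invert the polarity. Convert 11 to the 6,8-bis(pinacolboronate) by Miyaura borylation and couple with prenyl bromide or tert-butyl prenyl carbonate under Pd(0); the π-prenyl-Pd electrophile is attacked at its primary terminus, giving the linear product.

3. **Step 2 (nitrosative oxidation of the dibromophenolic chromanone).** Risks are incomplete oxime hydrolysis or side reactions of the free phenol. Fallback: build the 3-hydroxychromone from the acetophenone series instead. Take 3,5-dibromo-2,4-dihydroxyacetophenone through Vilsmeier–Haack (POCl3/DMF) to the 3-formylchromone, then Dakin/Baeyer–Villiger oxidation (mCPBA, mild hydrolysis) to give 4.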